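Late in the ash, birch and cedar runs you watch links fall rather than rise, and the chain length asked for follows from where they stand and how fast they fall.

| setting | ash | birch | cedar | summer | autumn |
|---|---|---|---|---|---|
| first end groups | 1.5 M | 1.5 M | 0.75 M | 1.5 M | 1.5 M |
| second end groups | 1.35 M | 1.35 M | 1.35 M | 1.35 M | 1.35 M |
| one-sided end groups | 0.050 M | 0.11 M | 0.075 M | 0.0750 M | 0.0750 M |
| remark | run made earlier | run made earlier | run made earlier |  |  |
| time |  |  |  | 5.0 d | 1.2 d |

| run | time / d | links / % |
|---|---|---|
| ash | 0.333 | 68.6 |
| ash | 0.500 | 71.3 |
| ash | 0.833 | 71.2 |
| ash | 1.04 | 71.2 |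
| ash | 1.67 | 70.7 |
| ash | 2.50 | 67.3 |
| ash | 4.00 | 65.5 |
| birch | 0.333 | 67.7 |
| birch | 0.500 | 69.5 |
| birch | 0.833 | 70.6 |
| birch | 1.04 | 70.2 |
| birch | 1.67 | 68.5 |
| birch | 2.50 | 66.0 |
| birch | 4.00 | 63.9 |
| cedar | 0.333 | 79.5 |
| cedar | 1.04 | 84.6 |
| cedar | 1.67 | 83.2 |
| cedar | 3.00 | 80.2 |
| cedar | 4.00 | 77.7 |

(standard deviation of a reading: 0.5 percentage points)

- each monomer carries two end groups and one-sided end groups one, which caps an end: a chain counts once for every two ends that are left, dead ends included; the units are half of the end groups of the two monomers charged
- steps under discussion: first end groups + second end groups -> links; first end groups + one-sided end groups -> capped ends; second end groups -> decomposed reagent; links -> over-reaction product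
- a link that another step uses up counts as cut, two dead ends; so do two ends of one kind that react with each other

1. which of the two ends with the longer chains by the average number of monomer units in a chain (unreacted monomers counted as chains of one) ("neither" if they lie within 10%) (summer / autumn / neither)
2. average number of monomer units in a chain (unreacted monomers counted as chains of one) at the end, summer
3. average number of monomer units in a chain (unreacted monomers counted as chains of one) at the end, autumn

- Between 1.04 d and 4.00 d the summed ash and birch readings shrink by 0.0300 d⁻¹: this is the cut share, the part of the standing links lost per day, a first-order loss.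
- Cedar, with half the first end groups, reads 0.0287 d⁻¹, so you can carry the share across recipes.
- Summer and autumn have a one-sided charge between those of ash and birch, so you take their mean reading at 1.04 d, 70.7%, as the level from which the fall starts. The first loss is then 0.0318 M d⁻¹.
- That rate slows as links go: it stands at 0.995 of its first value by 1.2 d, but at 0.888 by 5.0 d, and links follow the same factors.
- A cut link leaves two dead ends, so chains are units less links, with 1.43 M of units, and the average length, the number-average degree of polymerisation, is units over chains.
- Your reckoning gives summer 0.942 M of links and a length of 2.95. It gives autumn 1.06 M and 3.86.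
- The forecast, reckoned separately, chose autumn, with 2.97 (2.85 to 3.1) for summer and 3.88 (3.7 to 4.05) for autumn, holding that “every cut link adds two dead ends”. Your two lengths lie slightly below its values.
- The flask gives autumn: 2.89 for summer and 3.86 for autumn.

    first end groups + second end groups → links (k = 1.18 × 10⁻⁴ M⁻¹ s⁻¹)
    first end groups + one-sided end groups → capped ends (k = 0.00216 M⁻¹ s⁻¹)
    second end groups → decomposed reagent (k = 2.05 × 10⁻⁵ s⁻¹)
    links → over-reaction product (k = 3.82 × 10⁻⁷ s⁻¹)

- In autumn at 1.20 d, links are made more slowly than they are used up, each step taken net, the ratio being 0.0950. Summer's links go from 67.5% at 2.50 d to 62.1% at 5.00 d, a factor of 0.920 against 0.928 from the cut share. Autumn left until 12.0 d keeps 0.701 of its links against 0.723 from the share, and its chains shrink to 2.08.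

The readings come from a simulation with constants of no real substance.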